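The cycloheptane is numbered C1(ester)–C2–C3(Me)–C4–C5–C6(Me)–C10 and the cyclopentane C6–C7–C8–C9–C10. C10 and C4 stand 1,4 across the cycloheptane, so both can be α-carbons of one temporary cyclopentanone whose carbonyl carbon bridges them. The key step is the α,α′-annulation of the pyrrolidine enamine of a 3,3-disubstituted cyclopentanone with crotonoyl chloride. It forms C3–C4 and C1–C10 in one operation and gives a bicyclo[3.2.1]octane-2,8-dione that already holds the seven-membered ring, with C1 oxygenated and the C3 methyl in place. The bridge is later opened by alkoxide (retro-Claisen, then Dieckmann closure of the cyclopentane) and its carbon leaves as CO2.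

Key step: step 4

Remark: "Cb" is the temporary bridging carbonyl carbon. Compounds 7–16 are carried as epimer mixtures at C3/C4 (7–9 also at C10), centres that are erased in steps 5, 8 and 9, so their SMILES show only the defined centres. Hydroazulene names use azulene numbering (route C9 = C1, C6 = C3a, C4 = C5, C3 = C6, C1 = C8, C10 = C8a). The ligand enantiomer in step 1 is the one that gives (R)-3.

Step 1
Reactants: 1 3-methylcyclopent-2-en-1-one
Product: 3 (3R)-3-ethenyl-3-methylcyclopentan-1-one, via dimethylaluminium enolate 2 (not isolated)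
Conditions: CH2=CHMgBr, Me2AlCl, THF, −78 °C → rt; then 1, CuTC (5 mol %), chiral phosphoramidite or NHC ligand, Et2O, −30 °C; aq. NH4Cl
Reagents that add atoms: vinylmagnesium bromide C=C[Mg]Br
Why: Cu-catalysed asymmetric conjugate addition of an alkenylaluminium to a β-substituted cyclic enone, in which the chiral Cu complex delivers vinyl to one enantioface and so sets the quaternary centre (target C6); the aluminium enolate is protonated on work-up.

Step 2
Reactants: 3 (3R)-3-ethenyl-3-methylcyclopentan-1-one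
Product: 4 methyl 3-[(1S)-1-methyl-3-oxocyclopentyl]propanoate
Conditions: CO (10 bar), MeOH, Pd(OAc)2 (1 mol %), 1,2-bis(di-tert-butylphosphinomethyl)benzene, MsOH (cat.), 80 °C; aq. work-up
Reagents that add atoms: carbon monoxide [C-]#[O+]; methanol CO
Why: Pd-catalysed hydromethoxycarbonylation should give the linear ester, because the vinyl group on a quaternary carbon has no allylic hydrogen to isomerise and Pd goes to the terminal carbon; no stereocentre is touched (the descriptor changes only by priority).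

Step 3
Reactants: 4 methyl 3-[(1S)-1-methyl-3-oxocyclopentyl]propanoate
Product: 5 methyl 3-[(1R)-1-methyl-3-(pyrrolidin-1-yl)cyclopent-3-en-1-yl]propanoate
Conditions: pyrrolidine (1.5 equiv), TsOH (cat.), toluene, reflux, Dean–Stark trap; evaporate, use crude
Reagents that add atoms: pyrrolidine C1CCNC1
Why: Stork enamine formation, with the double bond placed towards the unhindered α-carbon (C4) and away from the quaternary carbon, which fixes the regiochemistry of step 4.

Step 4
Reactants: 5 methyl 3-[(1R)-1-methyl-3-(pyrrolidin-1-yl)cyclopent-3-en-1-yl]propanoate; 6 (2E)-but-2-enoyl chloride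
Product: 9 methyl 3-(2,6-dimethyl-4,8-dioxobicyclo[3.2.1]octan-6-yl)propanoate, via ketene iminium chloride 7 (not isolated), via bicyclic iminium chloride 8 (not isolated)
Conditions: 6 (1.05 equiv), MeCN, 0 °C → reflux, 16 h; then H2O, 60 °C
Reagents that add atoms: water O
Why: This is the known α,α′-annulation of a ketone enamine with an α,β-unsaturated acid chloride: N-acylation gives an N-acyl enammonium ion whose [3,3] shift (3-aza-Cope, equivalent to conjugate addition of the enamine carbon) joins C4 to the β-carbon of the crotonoyl unit (C3–C4) and releases a ketene in iminium 7. The iminium re-forms the enamine on the C10 side and that carbon is acylated by the ketene (C1–C10), closing the six-membered ring Cb–C10–C1–C2–C3–C4 in a 6-(enolendo)-exo-dig mode; the same bond completes the seven-membered carbocycle C1–C2–C3–C4–C5–C6–C10 as the periphery of the bicyclo[3.2.1]octane, and water hydrolyses iminium 8 to dione 9. The closest known reaction type is the conversion of cyclopentanone and cyclohexanone enamines with acryloyl or crotonoyl chloride into bicyclo[3.2.1]octane-2,8-diones and bicyclo[3.3.1]nonane-2,9-diones. The new centres C3, C4 and C10 need no control, since C10 becomes an enolate in step 5 and C3/C4 become sp2 in steps 8 and 9, while C6 is not touched. The selectivity that matters is which α-carbon bonds to which end of the C3 unit; it is secured by the enamine double bond lying on the C4 side, so that the β-carbon goes to C4 and the acyl carbon to C10, leaving the oxygen on C1 and the methyl on C3.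

Step 5
Reactants: 9 methyl 3-(2,6-dimethyl-4,8-dioxobicyclo[3.2.1]octan-6-yl)propanoate
Product: 11 prop-2-en-1-yl (3aR)-3a,6-dimethyl-1,8-dioxodecahydroazulene-5-carboxylate, via ring-opened keto diester 10 (not isolated)
Conditions: NaH (1.5 equiv), allyl alcohol/THF, 0 → 50 °C; AcOH quench
Reagents that add atoms: prop-2-en-1-ol (as its sodium alkoxide) C=CCO
Why: Retro-Claisen cleavage of the non-enolisable bridging ketone by alkoxide should give the C10 enolate of the C1 ketone and leave Cb as an allyl ester on C4 (10); the enolate then closes the cyclopentane by Dieckmann condensation on the side-chain ester, and the cyclic β-diketone enolate is the thermodynamic sink (no stereocentre is set, C10 being enolised).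

Step 6
Reactants: 11 prop-2-en-1-yl (3aR)-3a,6-dimethyl-1,8-dioxodecahydroazulene-5-carboxylate
Product: 12 prop-2-en-1-yl (3aR)-8-{[tert-butyl(dimethyl)silyl]oxy}-3a,6-dimethyl-1-oxo-1,2,3,3a,4,5,6,7-octahydroazulene-5-carboxylate
Conditions: TBSOTf (1.2 equiv), Et3N (2 equiv), CH2Cl2, −78 → 0 °C
Reagents that add atoms: tert-butyldimethylsilyl triflate CC(C)(C)[Si](C)(C)OS(=O)(=O)C(F)(F)F
Why: O-silylation of the enolised β-diketone; the enol double bond exocyclic to the five-membered ring (C10=C1) is the preferred one, so the C1 oxygen should be silylated and C9 should stay a ketone with C10 planar.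

Step 7
Reactants: 12 prop-2-en-1-yl (3aR)-8-{[tert-butyl(dimethyl)silyl]oxy}-3a,6-dimethyl-1-oxo-1,2,3,3a,4,5,6,7-octahydroazulene-5-carboxylate
Product: 14 prop-2-en-1-yl (1R,3aR,8aR)-1-hydroxy-3a,6-dimethyl-8-oxo-1-(propan-2-yl)decahydroazulene-5-carboxylate, via tertiary alcohol silyl enol ether 13 (not isolated)
Conditions: i-PrLi, CeCl3, THF, −78 °C; then TBAF/AcOH (1:1), THF, 0 °C
Reagents that add atoms: isopropyllithium [Li]C(C)C
Why: Organocerium 1,2-addition to the C9 carbonyl of the planar vinylogous silyl ester should occur anti to the pseudo-axial C6 methyl (OH cis to CH3) and be ketone-selective over the ester at −78 °C; buffered fluoride then unmasks the C1 ketone, and C10 is protonated to the trans-fused ketol, which is also expected to be the thermodynamic epimer (C1 anti to isopropyl and hydrogen-bonded to the cis hydroxyl).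

Step 8
Reactants: 14 prop-2-en-1-yl (1R,3aR,8aR)-1-hydroxy-3a,6-dimethyl-8-oxo-1-(propan-2-yl)decahydroazulene-5-carboxylate
Product: 15 prop-2-en-1-yl (1R,3aR,8aR)-1-hydroxy-3a,6-dimethyl-8-oxo-1-(propan-2-yl)-1,2,3,3a,4,5,8,8a-octahydroazulene-5-carboxylate
Conditions: IBX (2.5 equiv), 4-methoxypyridine N-oxide, DMSO, 25 °C
Reagents that add atoms: none
Why: IBX α,β-dehydrogenation of the ketone through its enol; only C2–C3 can be desaturated because C10 has no β-hydrogen (C6 and C9 are fully substituted), and no stereocentre is formed.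

Step 9
Reactants: 15 prop-2-en-1-yl (1R,3aR,8aR)-1-hydroxy-3a,6-dimethyl-8-oxo-1-(propan-2-yl)-1,2,3,3a,4,5,8,8a-octahydroazulene-5-carboxylate
Product: 17 (1R,3aR,8aR)-1-hydroxy-3a,6-dimethyl-1-(propan-2-yl)-1,2,3,3a,4,7-hexahydroazulen-8(8aH)-one, via carboxylic acid 16 (not isolated)
Conditions: Pd(PPh3)4 (5 mol %), HCO2H, Et3N, THF, 25 → 50 °C
Reagents that add atoms: none
Why: Tsuji deallylation frees the β,γ-unsaturated (vinylogous β-keto) acid 16, which should lose CO2 with transfer of hydrogen to C2, so the double bond moves to C3=C4 under near-neutral conditions and the bridge carbon of step 4 leaves as CO2.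

Step 10
Reactants: 17 (1R,3aR,8aR)-1-hydroxy-3a,6-dimethyl-1-(propan-2-yl)-1,2,3,3a,4,7-hexahydroazulen-8(8aH)-one
Product: 18 (1R,3aR,8S,8aS)-3a,6-dimethyl-1-(propan-2-yl)-1,2,3,3a,4,7,8,8a-octahydroazulene-1,8-diol
Conditions: Me4NBH(OAc)3, MeCN/AcOH, −30 → 0 °C
Reagents that add atoms: none
Why: Evans–Saksena reduction, in which the acetoxyborohydride bound to the tertiary C9 hydroxyl delivers hydride to the C1 carbonyl from the face of that hydroxyl and so gives the 1,3-anti diol (C1–OH on the face of H10); after this step C10 can no longer epimerise.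

Step 11
Reactants: 18 (1R,3aR,8S,8aS)-3a,6-dimethyl-1-(propan-2-yl)-1,2,3,3a,4,7,8,8a-octahydroazulene-1,8-diol
Product: 19 (1R,3aR,5S,6R,8S,8aS)-5,6-epoxy-3a,6-dimethyl-1-(propan-2-yl)decahydroazulene-1,8-diol
Conditions: VO(acac)2 (5 mol %), t-BuOOH, CH2Cl2, 0 °C → rt
Reagents that add atoms: tert-butyl hydroperoxide CC(C)(C)OO
Why: Vanadium-catalysed hydroxyl-directed epoxidation, in which the homoallylic C1 hydroxyl delivers the peroxide oxygen to the face of C3=C4 syn to itself and so sets C3 and C4.

Step 12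
Reactants: 19 (1R,3aR,5S,6R,8S,8aS)-5,6-epoxy-3a,6-dimethyl-1-(propan-2-yl)decahydroazulene-1,8-diol; 20 3,4-dimethoxybenzoyl chloride
Product: 21 (1R,3aR,5S,6R,8S,8aS)-5,6-epoxy-1-hydroxy-3a,6-dimethyl-1-(propan-2-yl)decahydroazulen-8-yl 3,4-dimethoxybenzoate
Conditions: 20 (1.5 equiv), Et3N, DMAP (cat.), CH2Cl2, rt
Reagents that add atoms: none
Why: DMAP-catalysed acylation should take the secondary C1 hydroxyl only, the tertiary C9 hydroxyl being inert and the epoxide stable to the basic conditions; no stereocentre is touched.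

Compound list
1 | 3-methylcyclopent-2-en-1-one | CC1=CC(=O)CC1 | starting material
2 | dimethylaluminium enolate of 3 (dimethyl[(3-ethenyl-3-methylcyclopent-1-en-1-yl)oxy]alumane, quaternary carbon as in 3) | C[Al](C)OC1=C[C@](C)(C=C)CC1 | intermediate
3 | (3R)-3-ethenyl-3-methylcyclopentan-1-one | O=C1CC[C@@](C)(C=C)C1 | intermediate
4 | methyl 3-[(1S)-1-methyl-3-oxocyclopentyl]propanoate | O=C1CC[C@@](C)(CCC(=O)OC)C1 | intermediate
5 | methyl 3-[(1R)-1-methyl-3-(pyrrolidin-1-yl)cyclopent-3-en-1-yl]propanoate | C1(N2CCCC2)=CC[C@@](C)(CCC(=O)OC)C1 | intermediate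
6 | (2E)-but-2-enoyl chloride | C/C=C/C(Cl)=O | starting material
7 | 1-[4-(3-methoxy-3-oxopropyl)-4-methyl-2-(4-oxobut-3-en-2-yl)cyclopentylidene]pyrrolidin-1-ium chloride (ketene iminium salt) | O=C=CC(C)C1C[C@@](C)(CCC(=O)OC)CC1=[N+]1CCCC1.[Cl-] | intermediate
8 | 1-[6-(3-methoxy-3-oxopropyl)-2,6-dimethyl-4-oxobicyclo[3.2.1]octan-8-ylidene]pyrrolidin-1-ium chloride | O=C1CC(C)C2C[C@@](C)(CCC(=O)OC)C1C2=[N+]1CCCC1.[Cl-] | intermediate
9 | methyl 3-(2,6-dimethyl-4,8-dioxobicyclo[3.2.1]octan-6-yl)propanoate (quaternary carbon as in 4) | O=C1CC(C)C2C[C@@](C)(CCC(=O)OC)C1C2=O | intermediate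
10 | prop-2-en-1-yl 6-(3-methoxy-3-oxopropyl)-2,6-dimethyl-4-oxocycloheptane-1-carboxylate | O=C1CC(C)C(C(=O)OCC=C)C[C@@](C)(CCC(=O)OC)C1 | intermediate
11 | prop-2-en-1-yl (3aR)-3a,6-dimethyl-1,8-dioxodecahydroazulene-5-carboxylate (enolised β-diketone) | O=C1CC(C)C(C(=O)OCC=C)C[C@@]2(C)CCC(=O)C12 | intermediate
12 | prop-2-en-1-yl (3aR)-8-{[tert-butyl(dimethyl)silyl]oxy}-3a,6-dimethyl-1-oxo-1,2,3,3a,4,5,6,7-octahydroazulene-5-carboxylate | CC(C)(C)[Si](C)(C)OC1=C2C(=O)CC[C@]2(C)CC(C(=O)OCC=C)C(C)C1 | intermediate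
13 | prop-2-en-1-yl (1R,3aR)-8-{[tert-butyl(dimethyl)silyl]oxy}-1-hydroxy-3a,6-dimethyl-1-(propan-2-yl)-1,2,3,3a,4,5,6,7-octahydroazulene-5-carboxylate | CC(C)(C)[Si](C)(C)OC1=C2[C@](O)(C(C)C)CC[C@]2(C)CC(C(=O)OCC=C)C(C)C1 | intermediate
14 | prop-2-en-1-yl (1R,3aR,8aR)-1-hydroxy-3a,6-dimethyl-8-oxo-1-(propan-2-yl)decahydroazulene-5-carboxylate | O=C1CC(C)C(C(=O)OCC=C)C[C@@]2(C)CC[C@@](O)(C(C)C)[C@H]12 | intermediate
15 | prop-2-en-1-yl (1R,3aR,8aR)-1-hydroxy-3a,6-dimethyl-8-oxo-1-(propan-2-yl)-1,2,3,3a,4,5,8,8a-octahydroazulene-5-carboxylate | O=C1C=C(C)C(C(=O)OCC=C)C[C@@]2(C)CC[C@@](O)(C(C)C)[C@H]12 | intermediate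
16 | (1R,3aR,8aR)-1-hydroxy-3a,6-dimethyl-8-oxo-1-(propan-2-yl)-1,2,3,3a,4,5,8,8a-octahydroazulene-5-carboxylic acid | O=C1C=C(C)C(C(=O)O)C[C@@]2(C)CC[C@@](O)(C(C)C)[C@H]12 | intermediate
17 | (1R,3aR,8aR)-1-hydroxy-3a,6-dimethyl-1-(propan-2-yl)-1,2,3,3a,4,7-hexahydroazulen-8(8aH)-one | O=C1CC(C)=CC[C@@]2(C)CC[C@@](O)(C(C)C)[C@H]12 | intermediate
18 | (1R,3aR,8S,8aS)-3a,6-dimethyl-1-(propan-2-yl)-1,2,3,3a,4,7,8,8a-octahydroazulene-1,8-diol | O[C@H]1CC(C)=CC[C@@]2(C)CC[C@@](O)(C(C)C)[C@H]12 | intermediate
19 | (1R,3aR,5S,6R,8S,8aS)-5,6-epoxy-3a,6-dimethyl-1-(propan-2-yl)decahydroazulene-1,8-diol | O[C@H]1C[C@@]3(C)O[C@H]3C[C@@]2(C)CC[C@@](O)(C(C)C)[C@H]12 | intermediate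
20 | 3,4-dimethoxybenzoyl chloride | COc1ccc(C(Cl)=O)cc1OC | starting material
21 | (1R,3aR,5S,6R,8S,8aS)-5,6-epoxy-1-hydroxy-3a,6-dimethyl-1-(propan-2-yl)decahydroazulen-8-yl 3,4-dimethoxybenzoate | COc1ccc(C(=O)O[C@H]2C[C@@]3(C)O[C@H]3C[C@@]3(C)CC[C@@](O)(C(C)C)[C@H]23)cc1OC | target

Total step count: 12. Longest linear sequence: 12 steps (1 → 21); 6 and 20 are used as purchased.

Steps most likely to fail

Step 4 is the first risk. After the C3–C4 bond has formed, the ketene may be captured intermolecularly, or the enamine may fail to re-form towards the neopentyl C10; direct C-acylation of the enamine at C4 would also attach the acyl carbon to the wrong α-carbon. The fallback forms the two bonds separately and in an unambiguous order. Setting out from 5, Stork Michael addition to tert-butyl (2E)-but-2-enoate (MeCN, reflux; aq. AcOH) should give methyl 3-[4-(4-tert-butoxy-4-oxobutan-2-yl)-1-methyl-3-oxocyclopentyl]propanoate F1. Trifluoroacetic acid then frees 3-[4-(3-methoxy-3-oxopropyl)-4-methyl-2-oxocyclopentyl]butanoic acid F2. Acid-mediated intramolecular C-acylation of the ketone at C10 (polyphosphoric acid, 80 °C) should close the six-membered ring and return to the route at 9.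

Step 5 is the second risk. The alkoxide may add to the C1 carbonyl and open the six-membered ring instead of the bridge, or the ester enolate at C8 may condense onto the bridge-derived ester and close the wrong Dieckmann ring. The fallback separates cleavage from ring closure. Setting out from 9, aqueous KOH in MeOH should cleave the bridging ketone hydrolytically and saponify the side chain to 6-(2-carboxyethyl)-2,6-dimethyl-4-oxocycloheptane-1-carboxylic acid F3. Allylation of both acids (allyl bromide, Cs2CO3, DMF) gives prop-2-en-1-yl 2,6-dimethyl-4-oxo-6-[3-oxo-3-(prop-2-en-1-yloxy)propyl]cycloheptane-1-carboxylate F4. Dieckmann condensation under conditions that form the ketone enolate first (KOt-Bu, 1.1 equiv, THF, 0 °C) then returns to the route at 11.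

Step 7 is the third risk. The hindered secondary organocerium may act as a base or as a hydride donor, or attack the allyl ester, instead of adding to C9, and the facial selectivity may be low. The fallback brings in the three carbons as an sp2 nucleophile and saturates them late. Setting out from 12, isopropenylmagnesium bromide/CeCl3 (THF, −78 °C) followed by TBAF/AcOH should give prop-2-en-1-yl 1-hydroxy-3a,6-dimethyl-8-oxo-1-(prop-1-en-2-yl)decahydroazulene-5-carboxylate F5. IBX dehydrogenation as in step 8 gives prop-2-en-1-yl 1-hydroxy-3a,6-dimethyl-8-oxo-1-(prop-1-en-2-yl)-1,2,3,3a,4,5,8,8a-octahydroazulene-5-carboxylate F6. Deallylative decarboxylation as in step 9 gives 1-hydroxy-3a,6-dimethyl-1-(prop-1-en-2-yl)-1,2,3,3a,4,7-hexahydroazulen-8(8aH)-one F7. Hydrogenation of the 1,1-disubstituted alkene in preference to the trisubstituted one (H2, RhCl(PPh3)3, benzene) returns to the route at 17.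

Further compounds
F1 | step 4 | methyl 3-[4-(4-tert-butoxy-4-oxobutan-2-yl)-1-methyl-3-oxocyclopentyl]propanoate (quaternary carbon as in 4) | O=C1C(C(C)CC(=O)OC(C)(C)C)C[C@@](C)(CCC(=O)OC)C1
F2 | step 4 | 3-[4-(3-methoxy-3-oxopropyl)-4-methyl-2-oxocyclopentyl]butanoic acid (quaternary carbon as in 4) | O=C1C(C(C)CC(=O)O)C[C@@](C)(CCC(=O)OC)C1
F3 | step 5 | 6-(2-carboxyethyl)-2,6-dimethyl-4-oxocycloheptane-1-carboxylic acid (quaternary carbon as in 9) | O=C1CC(C)C(C(=O)O)C[C@@](C)(CCC(=O)O)C1
F4 | step 5 | prop-2-en-1-yl 2,6-dimethyl-4-oxo-6-[3-oxo-3-(prop-2-en-1-yloxy)propyl]cycloheptane-1-carboxylate (quaternary carbon as in 9) | O=C1CC(C)C(C(=O)OCC=C)C[C@@](C)(CCC(=O)OCC=C)C1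
F5 | step 7 | prop-2-en-1-yl 1-hydroxy-3a,6-dimethyl-8-oxo-1-(prop-1-en-2-yl)decahydroazulene-5-carboxylate (ring centres arranged as in 14) | O=C1CC(C)C(C(=O)OCC=C)C[C@@]2(C)CC[C@@](O)(C(C)=C)[C@H]12
F6 | step 7 | prop-2-en-1-yl 1-hydroxy-3a,6-dimethyl-8-oxo-1-(prop-1-en-2-yl)-1,2,3,3a,4,5,8,8a-octahydroazulene-5-carboxylate (ring centres arranged as in 15) | O=C1C=C(C)C(C(=O)OCC=C)C[C@@]2(C)CC[C@@](O)(C(C)=C)[C@H]12
F7 | step 7 | 1-hydroxy-3a,6-dimethyl-1-(prop-1-en-2-yl)-1,2,3,3a,4,7-hexahydroazulen-8(8aH)-one (ring centres arranged as in 17) | O=C1CC(C)=CC[C@@]2(C)CC[C@@](O)(C(C)=C)[C@H]12
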